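In a one-step world, substrate meets free catalyst and comes out as product, partner has no say, and the order in partner is nought. The substrate columns look like that world: at 90.0 min birch holds 19.9% and elm 19.1%, level within the scatter, though the two differ in partner and second catalyst. But birch then shows product of 10.0%, so 70.1% of its substrate stands as something I can't read.

| setting | ash | elm | birch | flask |
|---|---|---|---|---|
| substrate | 1 M | 1 M | 1 M | 1.0 M |
| partner | 1.1 equiv | 1.1 equiv | 0.55 equiv | 1.10 equiv |
| free catalyst | 10 mol% | 10 mol% | 10 mol% | 10 mol% |
| second catalyst | 0.17 mol% | 0.66 mol% | 0.33 mol% | 0.33 mol% |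
| added ligand | 110 mM | 110 mM | 110 mM | 110 mM |
| remark | run made earlier | run made earlier | run made earlier |  |

| run | time / min | product / % | substrate / % |
|---|---|---|---|
| ash | 5.00 | 0.7 | 89.1 |
| ash | 15.0 | 1.8 | 71.4 |
| ash | 25.0 | 2.5 | 59.0 |
| ash | 40.0 | 4.9 | 45.5 |
| ash | 50.0 | 5.2 | 39.8 |
| ash | 80.0 | 8.9 | 23.2 |
| ash | 90.0 | 9.1 | 20.3 |
| elm | 12.0 | 4.9 | 76.9 |
| elm | 25.0 | 9.8 | 60.0 |
| elm | 40.0 | 14.7 | 45.2 |
| elm | 50.0 | 17.6 | 38.7 |
| elm | 60.0 | 20.8 | 32.4 |
| elm | 80.0 | 25.9 | 23.3 |
| elm | 90.0 | 29.5 | 19.1 |
| birch | 8.00 | 1.1 | 83.4 |
| birch | 25.0 | 3.7 | 61.1 |
| birch | 40.0 | 5.1 | 45.3 |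
| birch | 60.0 | 6.6 | 32.0 |
| birch | 90.0 | 10.0 | 19.9 |

(readings scatter by 0.5 percentage points)

- what was read earlier has a scatter of 0.5 percentage points, one standard deviation
- "the catalyst" is free catalyst with its forms; second catalyst is a second catalyst

* apparent order in partner when 50% of the substrate are converted (percent change of the rate of making product for one percent more partner charged)

I take that world as the nought of a scale on which one means product rising in step with partner. The neighbour of the flask is birch, with the same second catalyst and half the partner. The flask is unread, but its loading of second catalyst is the geometric middle of ash and elm. So I take the geometric mean of their product at 90.0 min, 16.4%, as my estimate of its product there, which is more than birch's reading. The logarithm of the product ratio over the logarithm of the partner ratio is then 0.712, give or take 0.0832 from the scatter of the readings; this is my partner order, the apparent order averaged over the span between the two charges and over the product made up to that time. At 90.0 min the flask and birch should stand level in substrate and apart in product, because partner acts beyond the loss of substrate: the order stands well clear of nought.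

The forecast puts the order at 0.7, in a range from 0.45 to 0.95, with the words “Slight saturation would lower the local value at 1.1 equiv to about 0.7.”

The flask gives 0.62, inside that range.

    substrate + free catalyst → free catalyst + open intermediate (k = 0.240 M⁻¹ min⁻¹)
    free catalyst + added ligand ⇌ idle complex (K = 6.10 M⁻¹, k = 0.160 M⁻¹ min⁻¹)
    second catalyst + open intermediate ⇌ catalyst intermediate (K = 15.0 M⁻¹, k = 35.0 M⁻¹ min⁻¹)
    second catalyst ⇌ dormant form (K = 11.0, k = 0.100 min⁻¹)
    partner + catalyst intermediate → second catalyst + product (k = 1.90 M⁻¹ min⁻¹)

This lies 0.0920 under my average, about one scatter. The simulated flask with twice the partner has its rate raised by a factor 1.43, and the same logarithms read 0.516 there, lower again. In the flask at 1.50 h open intermediate is made 1.88 times faster than it is used up, each step taken net, and it stands at 63.3% of the substrate charged against product at 16.7%.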